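**Retrosynthetic overview**

- The target is read as 18-acetoxylabda-8(17),13E-dien-15-oic acid (labdane numbering; β = face of the C10 methyl C20): 4α-CH2OAc (C18), 4β-CH3 (C19), 5α-H, 9α-H.
- The plan rests on quaternary C4 of ring A: it is bonded to C5 and carries the oxygenated carbon C18, so C18 can travel as a vinyl group and C4–C5 can be made by adding the γ-carbon of an allylboronate to a C5 ketone.
- Ring B (C5–C10) is bought as cyclohexane-1,3-dione and desymmetrised (C10). Ring A (C1–C5, C10) is closed second by intramolecular allylboration; C1–C4, C18 and C19 come from geranyl acetate.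
- After ring closure: vinyl to C18 carbinol; C5–OH removed by dehydration and hydrogen-atom-transfer hydrogenation (5α-H); C9 ketone to enol triflate, B-alkyl Suzuki coupling (C11–C13, C16), hydroboration/oxidation/Wittig (9α-H, C8=C17), Horner–Wadsworth–Emmons (C14, C15), acetate, ester release.

Key step: step 7

Assumption: the C9 carbinol of ketol 8 is taken as (R) (oxygen trans to the C10 methyl, cis to the tether). This centre is oxidised away in step 13, so only C10 of the enzymatic product reaches the target.

**Route**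

Step 1
Reactants: 1 geranyl acetate
Product: 3 (E)-3-methyl-6-oxohex-2-en-1-yl acetate, via ozonide 2 (not isolated)
Conditions: O3 (1.0 equiv), CH2Cl2, –78 °C; then Me2S, –78 °C → rt
Reagents that add atoms: ozone, O=[O+][O-]
Why: Ozonolysis with one equivalent of ozone should cleave only the electron-rich distal trisubstituted alkene, because the C2=C3 alkene is deactivated by the allylic acetate, and dimethyl sulfide reduces the ozonide to the aldehyde.

Step 2
Reactants: 3 (E)-3-methyl-6-oxohex-2-en-1-yl acetate; 4 cyclohexane-1,3-dione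
Product: 6 (E)-6-(2,6-dioxocyclohexyl)-3-methylhex-2-en-1-yl acetate, via alkylidene dione 5 (not isolated)
Conditions: Hantzsch ester (1.1 equiv), L-proline (cat.), CH2Cl2, rt
Reagents that add atoms: none
Why: Organocatalytic reductive alkylation, in which a proline-mediated Knoevenagel condensation gives the alkylidene dione and conjugate hydride transfer from the Hantzsch ester reduces it, so only mono-C-alkylation at C2 of the dione is possible.

Step 3
Reactants: 6 (E)-6-(2,6-dioxocyclohexyl)-3-methylhex-2-en-1-yl acetate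
Product: 7 (E)-3-methyl-6-(1-methyl-2,6-dioxocyclohexyl)hex-2-en-1-yl acetate
Conditions: MeI, K2CO3, acetone, reflux
Reagents that add atoms: iodomethane, CI
Why: C-alkylation of the stabilised dione enolate with iodomethane installs the C10 methyl (C20) and makes the two carbonyl groups enantiotopic, while the acetate survives the anhydrous carbonate and any O-methyl enol ether is hydrolysed back to 6 on acidic work-up.

Step 4
Reactants: 7 (E)-3-methyl-6-(1-methyl-2,6-dioxocyclohexyl)hex-2-en-1-yl acetate
Product: 8 (E)-6-[(1R,2R)-2-hydroxy-1-methyl-6-oxocyclohexyl]-3-methylhex-2-en-1-yl acetate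
Conditions: ketoreductase (anti-Prelog enzyme chosen by panel screening), NADP+ (cat.), i-PrOH, phosphate buffer pH 7, DMSO (5 vol%), 30 °C
Reagents that add atoms: none
Why: Enzymatic desymmetrising carbonyl reduction in which the enzyme must reduce the one enantiotopic carbonyl group that leaves C10 as (R); this ketol is the mirror image of the one baker's yeast usually gives with such diones, hence the screened anti-Prelog enzyme, and the C9 carbinol formed with it is erased in step 13.

Step 5
Reactants: 8 (E)-6-[(1R,2R)-2-hydroxy-1-methyl-6-oxocyclohexyl]-3-methylhex-2-en-1-yl acetate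
Product: 9 (E)-6-[(1R,2R)-2-(tert-butyldimethylsilyloxy)-1-methyl-6-oxocyclohexyl]-3-methylhex-2-en-1-yl acetate
Conditions: TBSOTf, 2,6-lutidine, CH2Cl2, –78 → 0 °C
Reagents that add atoms: tert-butyldimethylsilyl triflate, CC(C)(C)[Si](C)(C)OS(=O)(=O)C(F)(F)F
Why: Silylation of the hindered neopentyl secondary alcohol with the reactive silyl triflate, where the weak hindered base and low temperature avoid silyl enol ether formation and retro-aldol opening of the β-hydroxy ketone.

Step 6
Reactants: 9 (E)-6-[(1R,2R)-2-(tert-butyldimethylsilyloxy)-1-methyl-6-oxocyclohexyl]-3-methylhex-2-en-1-yl acetate; 10 bis(pinacolato)diboron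
Product: 11 (2R,3R)-3-(tert-butyldimethylsilyloxy)-2-methyl-2-[(E)-4-methyl-6-(4,4,5,5-tetramethyl-1,3,2-dioxaborolan-2-yl)hex-4-enyl]cyclohexan-1-one
Conditions: Pd2(dba)3 (cat.), DMSO, 50 °C
Reagents that add atoms: none
Why: Palladium-catalysed allylic borylation (Miyaura type), in which the π-allyl complex from the allylic acetate transmetalates with the acetate-activated diboron and couples at the less hindered terminus, should give the linear boronate with the E geometry retained and turns the formerly electrophilic allyl unit into a nucleophile at C4.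

Step 7
Reactants: 11 (2R,3R)-3-(tert-butyldimethylsilyloxy)-2-methyl-2-[(E)-4-methyl-6-(4,4,5,5-tetramethyl-1,3,2-dioxaborolan-2-yl)hex-4-enyl]cyclohexan-1-one
Product: 13 9α-(tert-butyldimethylsilyloxy)-4β,10β-dimethyl-4α-vinyl-cis-decalin-5β-ol, via borate ester 12 (not isolated)
Conditions: PhMe, 100 °C, sealed tube; then 1 M aq. NaOH, THF, rt
Reagents that add atoms: none
Why: Thermal intramolecular allylboration in which boron coordinates the C5 carbonyl oxygen and the γ-carbon C4 is delivered through a closed six-membered chair (B, O, C5, C4 and the two remaining allyl carbons); the closest known reaction types are the cyclisation of ω-oxo (E)-2-alkenylboronates to trans-2-vinylcycloalkanols and the addition of γ,γ-disubstituted allylboronates to ketones. Ring A closes in a 6-exo-trig mode at the carbonyl carbon with the allyl double bond outside the new ring, where it remains as the C4 vinyl group. C4 is controlled by the E geometry, which holds C3 equatorial and C19 axial in the chair, together with the equatorial place that quaternary C10 takes at C5: with both tether ends equatorial (a trans-fused bicyclic array) C19 becomes axial on ring A and syn to C20 while the vinyl group is equatorial (α). C5 follows from the same array, since C6 is then axial on ring A, which the existing ring B allows only with C9 equatorial and C20 axial at C10, so the hydroxyl ends up cis to C20 (cis-fused decalin). The step needs this chair to win over the one with C10 axial (which would give the C4 epimer); the size difference between quaternary C10 and the C6 methylene and the geometric purity of the boronate secure it, at the price of a syn 1,3 contact between C19 and C20 that may call for prolonged heating.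

Step 8
Reactants: 13 9α-(tert-butyldimethylsilyloxy)-4β,10β-dimethyl-4α-vinyl-cis-decalin-5β-ol
Product: 16 9α-(tert-butyldimethylsilyloxy)-4α-(hydroxymethyl)-4β,10β-dimethyl-cis-decalin-5β-ol, via ozonide 14 (not isolated), via hydroxy aldehyde 15 (not isolated)
Conditions: O3, CH2Cl2, –78 °C; then NaBH4, MeOH, –78 → 0 °C
Reagents that add atoms: ozone, O=[O+][O-]
Why: Ozonolysis of the only alkene followed by borohydride reduction of the ozonide in the same flask turns the vinyl group into the C18 carbinol, and the cold hydride quench should reduce the β-hydroxy aldehyde before retro-aldol cleavage of the new C4–C5 bond can compete.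

Step 9
Reactants: 16 9α-(tert-butyldimethylsilyloxy)-4α-(hydroxymethyl)-4β,10β-dimethyl-cis-decalin-5β-ol
Product: 17 9α-(tert-butyldimethylsilyloxy)-4α-[(4-methoxybenzyloxy)methyl]-4β,10β-dimethyl-cis-decalin-5β-ol
Conditions: NaH, PMBCl, Bu4NI (cat.), DMF, 0 °C → rt
Reagents that add atoms: 4-methoxybenzyl chloride, COc1ccc(CCl)cc1
Why: Williamson etherification of the primary alkoxide only, because the C5 tertiary alkoxide between two quaternary carbons is too hindered to react and the 9α-silyl ether, trans to the 5β-oxygen, cannot migrate; the PMB ether is chosen to survive strong base, borane, ylides and mild acid and to leave oxidatively at the end.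

Step 10
Reactants: 17 9α-(tert-butyldimethylsilyloxy)-4α-[(4-methoxybenzyloxy)methyl]-4β,10β-dimethyl-cis-decalin-5β-ol
Product: 19 9α-(tert-butyldimethylsilyloxy)-4α-[(4-methoxybenzyloxy)methyl]-4β,10β-dimethyl-Δ5(6)-octalin, via chlorosulfite 18 (not isolated)
Conditions: SOCl2, pyridine, CH2Cl2, –20 → 0 °C
Reagents that add atoms: none
Why: Dehydration by anti elimination from the chlorosulfite, in which C4 and C10 are quaternary so the only β-hydrogens sit on C6 and the alkene can form only as C5=C6, the axial 5β-oxygen having an antiperiplanar 6α-hydrogen.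

Step 11
Reactants: 19 9α-(tert-butyldimethylsilyloxy)-4α-[(4-methoxybenzyloxy)methyl]-4β,10β-dimethyl-Δ5(6)-octalin
Product: 20 9α-(tert-butyldimethylsilyloxy)-4α-[(4-methoxybenzyloxy)methyl]-4β,10β-dimethyl-trans-decalin
Conditions: Mn(dpm)3 (cat.), PhSiH3, t-BuOOH, i-PrOH, rt
Reagents that add atoms: none
Why: Metal-hydride hydrogen-atom-transfer hydrogenation, in which hydrogen-atom transfer to C6 gives the tertiary C5 radical and this is quenched from the α face opposite the axial methyl groups C19 and C20, should set 5α-H (trans fusion) and leaves the PMB ether, which heterogeneous hydrogenation would cleave, untouched.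

Step 12
Reactants: 20 9α-(tert-butyldimethylsilyloxy)-4α-[(4-methoxybenzyloxy)methyl]-4β,10β-dimethyl-trans-decalin
Product: 21 4α-[(4-methoxybenzyloxy)methyl]-4β,10β-dimethyl-trans-decalin-9α-ol
Conditions: HF (48% aq.), MeCN, rt
Reagents that add atoms: none
Why: Fluoride-driven desilylation (Si–F bond formation) frees the C9 alcohol, and the PMB ether is stable to aqueous HF in acetonitrile.

Step 13
Reactants: 21 4α-[(4-methoxybenzyloxy)methyl]-4β,10β-dimethyl-trans-decalin-9α-ol
Product: 22 4α-[(4-methoxybenzyloxy)methyl]-4β,10β-dimethyl-trans-decalin-9-one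
Conditions: Dess–Martin periodinane, CH2Cl2, rt
Reagents that add atoms: none
Why: Dess–Martin oxidation of the secondary alcohol under neutral conditions gives the C9 ketone and removes the auxiliary C9 stereocentre of step 4.

Step 14
Reactants: 22 4α-[(4-methoxybenzyloxy)methyl]-4β,10β-dimethyl-trans-decalin-9-one
Product: 23 4α-[(4-methoxybenzyloxy)methyl]-4β,10β-dimethyl-Δ8(9)-octalin-9-yl triflate
Conditions: KN(SiMe3)2, PhNTf2, THF, –78 °C
Reagents that add atoms: N-phenylbis(trifluoromethanesulfonimide), O=S(=O)(N(c1ccccc1)S(=O)(=O)C(F)(F)F)C(F)(F)F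
Why: Enolate O-triflation, in which C10 is quaternary so the ketone can enolise only towards C8 and a single enol triflate (C8=C9) results.

Step 15
Reactants: 23 4α-[(4-methoxybenzyloxy)methyl]-4β,10β-dimethyl-Δ8(9)-octalin-9-yl triflate; 24 2-methyl-2-vinyl-1,3-dioxolane
Product: 26 18-(4-methoxybenzyloxy)-14,15,17-trinorlabd-8-en-13-one ethylene ketal, via alkylborane 25 (not isolated)
Conditions: 24, 9-BBN-H, THF, 0 °C → rt; then 23, Pd(dppf)Cl2 (cat.), AsPh3, Cs2CO3, DMF/H2O, 50 °C
Reagents that add atoms: none
Why: B-alkyl Suzuki–Miyaura coupling, in which 9-BBN adds anti-Markovnikov to the vinyl ketal and the primary alkylborane transmetalates to the vinylpalladium species from the triflate, forms C9–C11 and brings in C11, C12, C13 and C16 with C13 masked as the dioxolane.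

Step 16
Reactants: 26 18-(4-methoxybenzyloxy)-14,15,17-trinorlabd-8-en-13-one ethylene ketal
Product: 28 8α-hydroxy-18-(4-methoxybenzyloxy)-14,15,17-trinorlabdan-13-one ethylene ketal, via C8 borane 27 (not isolated)
Conditions: BH3·THF, THF, 0 °C → rt; then NaOH, H2O2, 0 °C → rt
Reagents that add atoms: hydrogen peroxide, OO
Why: Hydroboration–oxidation, in which borane adds syn from the α face opposite the axial C10 methyl with boron at the less substituted C8 and hydrogen at C9, sets 9α-H (chain β, equatorial), and oxidation with retention gives the 8α-alcohol.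

Step 17
Reactants: 28 8α-hydroxy-18-(4-methoxybenzyloxy)-14,15,17-trinorlabdan-13-one ethylene ketal
Product: 29 18-(4-methoxybenzyloxy)-14,15,17-trinorlabdane-8,13-dione 13-ethylene ketal
Conditions: Dess–Martin periodinane, CH2Cl2, rt
Reagents that add atoms: none
Why: Dess–Martin oxidation gives the C8 ketone, and C9, now α to it, already carries its chain in the thermodynamically preferred equatorial position so it cannot be lost by epimerisation.

Step 18
Reactants: 29 18-(4-methoxybenzyloxy)-14,15,17-trinorlabdane-8,13-dione 13-ethylene ketal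
Product: 30 18-(4-methoxybenzyloxy)-14,15-dinorlabd-8(17)-en-13-one ethylene ketal
Conditions: Ph3PCH3Br, KOt-Bu, PhMe, rt → 80 °C
Reagents that add atoms: methyltriphenylphosphonium bromide, C[P+](c1ccccc1)(c1ccccc1)c1ccccc1.[Br-]
Why: Wittig methylenation of the only free ketone with the unstabilised ylide introduces C17 as the exocyclic methylene, and any enolisation of this α-branched ketone returns the same C9 configuration.

Step 19
Reactants: 30 18-(4-methoxybenzyloxy)-14,15-dinorlabd-8(17)-en-13-one ethylene ketal
Product: 31 18-(4-methoxybenzyloxy)-14,15-dinorlabd-8(17)-en-13-one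
Conditions: PPTS (cat.), acetone/H2O, 50 °C
Reagents that add atoms: water, O
Why: Acetal hydrolysis with a weak acid liberates the C13 methyl ketone without migration of the exocyclic alkene or loss of the PMB ether.

Step 20
Reactants: 31 18-(4-methoxybenzyloxy)-14,15-dinorlabd-8(17)-en-13-one; 32 allyl diethylphosphonoacetate
Product: 33 allyl 18-(4-methoxybenzyloxy)labda-8(17),13E-dien-15-oate
Conditions: NaH, THF, 0 °C → 50 °C
Reagents that add atoms: none
Why: Horner–Wadsworth–Emmons olefination of the methyl ketone adds C14 and C15 as the allyl ester, the E isomer (chain trans to the ester) should predominate, and the minor Z isomer is to be removed by chromatography.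

Step 21
Reactants: 33 allyl 18-(4-methoxybenzyloxy)labda-8(17),13E-dien-15-oate
Product: 34 allyl 18-hydroxylabda-8(17),13E-dien-15-oate
Conditions: DDQ, CH2Cl2/pH 7 buffer, 0 °C → rt
Reagents that add atoms: none
Why: Oxidative PMB cleavage (hydride abstraction from the electron-rich benzylic position by DDQ, then hydrolysis of the oxocarbenium ion) frees the C18 alcohol while the isolated alkene, the enoate and the allyl ester are inert.

Step 22
Reactants: 34 allyl 18-hydroxylabda-8(17),13E-dien-15-oate
Product: 35 allyl 18-acetoxylabda-8(17),13E-dien-15-oate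
Conditions: Ac2O, pyridine, DMAP (cat.), CH2Cl2, rt
Reagents that add atoms: acetic anhydride, CC(=O)OC(C)=O
Why: Nucleophile-catalysed acylation of the neopentyl primary alcohol gives the C18 acetate.

Step 23
Reactants: 35 allyl 18-acetoxylabda-8(17),13E-dien-15-oate
Product: 36 18-acetoxylabda-8(17),13E-dien-15-oic acid
Conditions: Pd(PPh3)4 (cat.), morpholine, THF, rt; dilute aq. citric acid work-up
Reagents that add atoms: none
Why: Palladium-catalysed deallylation of Tsuji–Trost type, in which zerovalent palladium ionises the allyl ester and morpholine captures the allyl group, releases the acid under near-neutral conditions that leave the acetate, the exocyclic alkene and the E enoate untouched.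

**Compound list**

1 | geranyl acetate, (E)-3,7-dimethylocta-2,6-dien-1-yl acetate | CC(C)=CCC/C(C)=C/COC(C)=O | starting material
2 | (E)-5-(5,5-dimethyl-1,2,4-trioxolan-3-yl)-3-methylpent-2-en-1-yl acetate (ozonide) | CC1(C)OOC(CC/C(C)=C/COC(C)=O)O1 | intermediate
3 | (E)-3-methyl-6-oxohex-2-en-1-yl acetate | O=CCC/C(C)=C/COC(C)=O | intermediate
4 | cyclohexane-1,3-dione | O=C1CCCC(=O)C1 | starting material
5 | (E)-6-(2,6-dioxocyclohexylidene)-3-methylhex-2-en-1-yl acetate | O=C1CCCC(=O)C1=CCC/C(C)=C/COC(C)=O | intermediate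
6 | (E)-6-(2,6-dioxocyclohexyl)-3-methylhex-2-en-1-yl acetate (drawn as the diketo form) | O=C1CCCC(=O)C1CCC/C(C)=C/COC(C)=O | intermediate
7 | (E)-3-methyl-6-(1-methyl-2,6-dioxocyclohexyl)hex-2-en-1-yl acetate | O=C1CCCC(=O)C1(C)CCC/C(C)=C/COC(C)=O | intermediate
8 | (E)-6-[(1R,2R)-2-hydroxy-1-methyl-6-oxocyclohexyl]-3-methylhex-2-en-1-yl acetate | O=C1CCC[C@@H](O)[C@@]1(C)CCC/C(C)=C/COC(C)=O | intermediate
9 | (E)-6-[(1R,2R)-2-(tert-butyldimethylsilyloxy)-1-methyl-6-oxocyclohexyl]-3-methylhex-2-en-1-yl acetate | O=C1CCC[C@@H](O[Si](C)(C)C(C)(C)C)[C@@]1(C)CCC/C(C)=C/COC(C)=O | intermediate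
10 | bis(pinacolato)diboron | CC1(C)OB(OC1(C)C)B1OC(C)(C)C(C)(C)O1 | starting material
11 | (2R,3R)-3-(tert-butyldimethylsilyloxy)-2-methyl-2-[(E)-4-methyl-6-(4,4,5,5-tetramethyl-1,3,2-dioxaborolan-2-yl)hex-4-enyl]cyclohexan-1-one (key-step precursor) | O=C1CCC[C@@H](O[Si](C)(C)C(C)(C)C)[C@@]1(C)CCC/C(C)=C/CB1OC(C)(C)C(C)(C)O1 | intermediate
12 | 5β-O-pinacol borate ester of 13 | C1CC[C@@H](O[Si](C)(C)C(C)(C)C)[C@@]2(C)CCC[C@@](C)(C=C)[C@@]12OB1OC(C)(C)C(C)(C)O1 | intermediate
13 | 9α-(tert-butyldimethylsilyloxy)-4β,10β-dimethyl-4α-vinyl-cis-decalin-5β-ol (key-step product; 5-OH cis to C20) | C1CC[C@@H](O[Si](C)(C)C(C)(C)C)[C@@]2(C)CCC[C@@](C)(C=C)[C@@]12O | intermediate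
14 | ozonide of 13 (4α-(1,2,4-trioxolan-3-yl)) | C1CC[C@@H](O[Si](C)(C)C(C)(C)C)[C@@]2(C)CCC[C@@](C)(C3OCOO3)[C@@]12O | intermediate
15 | 9α-(tert-butyldimethylsilyloxy)-5β-hydroxy-4β,10β-dimethyl-cis-decalin-4α-carbaldehyde | C1CC[C@@H](O[Si](C)(C)C(C)(C)C)[C@@]2(C)CCC[C@@](C)(C=O)[C@@]12O | intermediate
16 | 9α-(tert-butyldimethylsilyloxy)-4α-(hydroxymethyl)-4β,10β-dimethyl-cis-decalin-5β-ol | C1CC[C@@H](O[Si](C)(C)C(C)(C)C)[C@@]2(C)CCC[C@@](C)(CO)[C@@]12O | intermediate
17 | 9α-(tert-butyldimethylsilyloxy)-4α-[(4-methoxybenzyloxy)methyl]-4β,10β-dimethyl-cis-decalin-5β-ol | C1CC[C@@H](O[Si](C)(C)C(C)(C)C)[C@@]2(C)CCC[C@@](C)(COCc3ccc(OC)cc3)[C@@]12O | intermediate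
18 | 5β-chlorosulfite of 17 | C1CC[C@@H](O[Si](C)(C)C(C)(C)C)[C@@]2(C)CCC[C@@](C)(COCc3ccc(OC)cc3)[C@@]12OS(Cl)=O | intermediate
19 | 9α-(tert-butyldimethylsilyloxy)-4α-[(4-methoxybenzyloxy)methyl]-4β,10β-dimethyl-Δ5(6)-octalin (C5=C6) | C1CC=C2[C@](C)(COCc3ccc(OC)cc3)CCC[C@]2(C)[C@@H]1O[Si](C)(C)C(C)(C)C | intermediate
20 | 9α-(tert-butyldimethylsilyloxy)-4α-[(4-methoxybenzyloxy)methyl]-4β,10β-dimethyl-trans-decalin (5α-H) | C1CC[C@H]2[C@](C)(COCc3ccc(OC)cc3)CCC[C@]2(C)[C@@H]1O[Si](C)(C)C(C)(C)C | intermediate
21 | 4α-[(4-methoxybenzyloxy)methyl]-4β,10β-dimethyl-trans-decalin-9α-ol | C1CC[C@H]2[C@](C)(COCc3ccc(OC)cc3)CCC[C@]2(C)[C@@H]1O | intermediate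
22 | 4α-[(4-methoxybenzyloxy)methyl]-4β,10β-dimethyl-trans-decalin-9-one | C1CC[C@H]2[C@](C)(COCc3ccc(OC)cc3)CCC[C@]2(C)C1=O | intermediate
23 | 4α-[(4-methoxybenzyloxy)methyl]-4β,10β-dimethyl-Δ8(9)-octalin-9-yl triflate (5α-H) | FC(F)(F)S(=O)(=O)OC1=CCC[C@H]2[C@](C)(COCc3ccc(OC)cc3)CCC[C@]12C | intermediate
24 | 2-methyl-2-vinyl-1,3-dioxolane | C=CC1(C)OCCO1 | starting material
25 | 9-[2-(2-methyl-1,3-dioxolan-2-yl)ethyl]-9-borabicyclo[3.3.1]nonane | CC1(CCB2C3CCCC2CCC3)OCCO1 | intermediate
26 | 18-(4-methoxybenzyloxy)-14,15,17-trinorlabd-8-en-13-one ethylene ketal | CC1(CCC2=CCC[C@H]3[C@](C)(COCc4ccc(OC)cc4)CCC[C@]23C)OCCO1 | intermediate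
27 | 8α-boryl adduct of 26 (8α-BH2, 9α-H) | B[C@@H]1CC[C@H]2[C@](C)(COCc3ccc(OC)cc3)CCC[C@]2(C)[C@H]1CCC1(C)OCCO1 | intermediate
28 | 8α-hydroxy-18-(4-methoxybenzyloxy)-14,15,17-trinorlabdan-13-one ethylene ketal (9α-H) | O[C@@H]1CC[C@H]2[C@](C)(COCc3ccc(OC)cc3)CCC[C@]2(C)[C@H]1CCC1(C)OCCO1 | intermediate
29 | 18-(4-methoxybenzyloxy)-14,15,17-trinorlabdane-8,13-dione 13-ethylene ketal | O=C1CC[C@H]2[C@](C)(COCc3ccc(OC)cc3)CCC[C@]2(C)[C@H]1CCC1(C)OCCO1 | intermediate
30 | 18-(4-methoxybenzyloxy)-14,15-dinorlabd-8(17)-en-13-one ethylene ketal | C=C1CC[C@H]2[C@](C)(COCc3ccc(OC)cc3)CCC[C@]2(C)[C@H]1CCC1(C)OCCO1 | intermediate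
31 | 18-(4-methoxybenzyloxy)-14,15-dinorlabd-8(17)-en-13-one | C=C1CC[C@H]2[C@](C)(COCc3ccc(OC)cc3)CCC[C@]2(C)[C@H]1CCC(C)=O | intermediate
32 | allyl diethylphosphonoacetate | C=CCOC(=O)CP(=O)(OCC)OCC | starting material
33 | allyl 18-(4-methoxybenzyloxy)labda-8(17),13E-dien-15-oate | C=C1CC[C@H]2[C@](C)(COCc3ccc(OC)cc3)CCC[C@]2(C)[C@H]1CC/C(C)=C/C(=O)OCC=C | intermediate
34 | allyl 18-hydroxylabda-8(17),13E-dien-15-oate | C=C1CC[C@H]2[C@](C)(CO)CCC[C@]2(C)[C@H]1CC/C(C)=C/C(=O)OCC=C | intermediate
35 | allyl 18-acetoxylabda-8(17),13E-dien-15-oate | C=C1CC[C@H]2[C@](C)(COC(C)=O)CCC[C@]2(C)[C@H]1CC/C(C)=C/C(=O)OCC=C | intermediate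
36 | 18-acetoxylabda-8(17),13E-dien-15-oic acid (CNP0360430.2) | C=C1CC[C@H]2[C@](C)(COC(C)=O)CCC[C@]2(C)[C@H]1CC/C(C)=C/C(=O)O | target

**Step count and risks**

Total step count: 23. Longest linear sequence: 23 steps (1 to 36); compounds 4, 10, 24 and 32 are purchased.

The three steps most likely to fail:

1. Key step (step 7). Bond formation between the γ,γ-disubstituted allyl terminus and the α-quaternary ketone may be too slow with the pinacol boronate. Prolonged heating could then erode the alkene geometry or allow a 1,3-boron shift, and that would leak into the C4 epimer. The fallback sets out from 11. KHF2 in MeOH/H2O at rt should convert the pinacol ester into the potassium allyltrifluoroborate F1. BF3·OEt2 in CH2Cl2 at –78 °C then strips fluoride to give the much more electrophilic allyldifluoroborane F2, which should add to the ketone through the same closed chair at low temperature to give the difluoroborate ester F3. Aqueous NaHCO3 work-up returns to the route at 13.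

2. B-alkyl Suzuki coupling (step 15). Oxidative addition and transmetalation at the triflate next to quaternary C10 may be slow, so that β-hydride elimination or protodeboronation of the alkylborane and hydrolysis of the triflate take over. The fallback sets out from 23 and uses a small sp2 partner without an sp3 organometallic. A Heck reaction with methyl vinyl ketone (Pd(OAc)2, PPh3, Et3N, DMF, 70 °C) should give the (E)-dienone F4. Conjugate reduction of the enone with [(Ph3P)CuH]6 in toluene at rt should give the saturated methyl ketone F5 with the C8=C9 alkene intact. Ketalisation (ethylene glycol, PPTS, benzene, reflux with water removal) returns to the route at 26.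

3. Enzymatic desymmetrisation (step 4). The panel may not contain an enzyme that discriminates the two enantiotopic carbonyl groups in the needed sense, since yeast-type enzymes favour the mirror-image ketol, and esterase activity in the preparation may hydrolyse the acetate. The fallback sets out from 7 and uses small-molecule catalysis: Corey–Bakshi–Shibata reduction with (S)-2-methyl-CBS-oxazaborolidine (cat.) and catecholborane (0.6 equiv) in toluene at –78 °C. By the usual model this gives the (R) carbinol, and with hydride arriving anti to the long tether it selects the carbonyl group that leaves C10 as (R). The first product is the catechol borate ester F6, and aqueous work-up returns to the route at 8.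

Further compounds
F1 | step 7 | potassium trifluoroborate from 11, potassium (E)-6-[(1R,2R)-2-(tert-butyldimethylsilyloxy)-1-methyl-6-oxocyclohexyl]-3-methylhex-2-enyltrifluoroborate | O=C1CCC[C@@H](O[Si](C)(C)C(C)(C)C)[C@@]1(C)CCC/C(C)=C/C[B-](F)(F)F.[K+]
F2 | step 7 | allyldifluoroborane from F1 (not isolated) | O=C1CCC[C@@H](O[Si](C)(C)C(C)(C)C)[C@@]1(C)CCC/C(C)=C/CB(F)F
F3 | step 7 | 5β-O-difluoroborate ester of 13 (not isolated) | C1CC[C@@H](O[Si](C)(C)C(C)(C)C)[C@@]2(C)CCC[C@@](C)(C=C)[C@@]12OB(F)F
F4 | step 15 | (11E)-18-(4-methoxybenzyloxy)-14,15,17-trinorlabda-8,11-dien-13-one | CC(=O)/C=C/C1=CCC[C@H]2[C@](C)(COCc3ccc(OC)cc3)CCC[C@]12C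
F5 | step 15 | 18-(4-methoxybenzyloxy)-14,15,17-trinorlabd-8-en-13-one | CC(=O)CCC1=CCC[C@H]2[C@](C)(COCc3ccc(OC)cc3)CCC[C@]12C
F6 | step 4 | catechol borate ester of 8 (not isolated) | O=C1CCC[C@@H](OB2Oc3ccccc3O2)[C@@]1(C)CCC/C(C)=C/COC(C)=O
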